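**Strategy.** Everything rests on cutting the upper pyran ring C between C3 and C4. C4 is the one carbon that carries both ring A and ring D (C8 of the catechin unit), so it is brought in as a 1,1-diarylethene; C3 is the vinyl carbon of an aryl 1-arylallyl ether whose stereocentre C2 (bearing ring B and O1) comes from an iridium-catalysed allylic etherification. Ring-closing metathesis joins C3 to C4 as a 2H-chromene alkene within the fully assembled, perbenzylated skeleton. Syn hydroboration anti to the C2 aryl group then installs the C3 hydroxyl and C4 hydrogen in the all-trans array, and hydrogenolysis of nine benzyl ethers gives the target.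

Key step: step 10

Remark: the target is read as a (2R,3S,4S)-7,8,3',4'-tetrahydroxyflavan-3-ol unit (aryl groups at C2 and C4 cis to each other, both trans to the 3-OH) joined through C4 to C8 of (+)-catechin (2R,3S).
Assumption: the (Sa,Sc,Sc) enantiomer of the phosphoramidite ligand is taken to give the (S)-ether in step 8; if the sense of induction is the opposite, the mirror-image ligand is used.

**Route**

Step 1
Reactants: 1 (+)-catechin
Product: 2 5,7,3',4'-tetra-O-benzyl-(+)-catechin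
Conditions: BnBr (4.4 equiv), K2CO3, DMF, 0 °C → rt
Reagents that add atoms: benzyl bromide, BrCc1ccccc1
Why: Williamson etherification with a weak base benzylates the four phenols and leaves the secondary 3-OH and the C2/C3 stereocentres untouched.

Step 2
Reactants: 2 5,7,3',4'-tetra-O-benzyl-(+)-catechin
Product: 3 8-bromo-5,7,3',4'-tetra-O-benzyl-(+)-catechin
Conditions: NBS (1.0 equiv), CH2Cl2, −78 °C → rt
Reagents that add atoms: N-bromosuccinimide, O=C1CCC(=O)N1Br
Why: Electrophilic aromatic bromination of the phloroglucinol-type ring is expected at C8, the position known to react first in 5,7-di-O-benzyl flavan-3-ols.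

Step 3
Reactants: 3 8-bromo-5,7,3',4'-tetra-O-benzyl-(+)-catechin
Product: 4 8-bromo-3,5,7,3',4'-penta-O-benzyl-(+)-catechin
Conditions: NaH, BnBr, Bu4NI (cat.), DMF, 0 °C → rt
Reagents that add atoms: benzyl bromide, BrCc1ccccc1
Why: Williamson etherification of the secondary alkoxide removes the only acidic proton before the later halogen–lithium exchange.

Step 4
Reactants: 5 gallacetophenone (1-(2,3,4-trihydroxyphenyl)ethan-1-one)
Product: 6 1-[3,4-bis(benzyloxy)-2-hydroxyphenyl]ethan-1-one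
Conditions: BnBr (2.1 equiv), K2CO3 (2.2 equiv), acetone, reflux
Reagents that add atoms: benzyl bromide, BrCc1ccccc1
Why: Williamson etherification takes the 4- and 3-OH first because the 2-OH is held in a hydrogen bond to the acetyl carbonyl and is the least nucleophilic.

Step 5
Reactants: 7 3,4-bis(benzyloxy)benzaldehyde
Product: 8 ethyl (E)-3-[3,4-bis(benzyloxy)phenyl]prop-2-enoate
Conditions: Ph3P=CHCO2Et, CH2Cl2, rt
Reagents that add atoms: (ethoxycarbonylmethylene)triphenylphosphorane, CCOC(=O)C=P(c1ccccc1)(c1ccccc1)c1ccccc1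
Why: Wittig olefination with a stabilised ylide gives the (E)-cinnamate.

Step 6
Reactants: 8 ethyl (E)-3-[3,4-bis(benzyloxy)phenyl]prop-2-enoate
Product: 9 (E)-3-[3,4-bis(benzyloxy)phenyl]prop-2-en-1-ol
Conditions: i-Bu2AlH (2.2 equiv), CH2Cl2, −78 → 0 °C
Reagents that add atoms: none
Why: 1,2-Reduction of the conjugated ester by the aluminium hydride gives the allylic alcohol without touching the alkene or the benzyl ethers.

Step 7
Reactants: 9 (E)-3-[3,4-bis(benzyloxy)phenyl]prop-2-en-1-ol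
Product: 10 (E)-3-[3,4-bis(benzyloxy)phenyl]prop-2-en-1-yl methyl carbonate
Conditions: ClCO2Me, pyridine, CH2Cl2, 0 °C
Reagents that add atoms: methyl chloroformate, COC(=O)Cl
Why: O-Acylation of the primary alcohol gives the linear allylic carbonate needed for iridium allyl formation.

Step 8
Reactants: 6 1-[3,4-bis(benzyloxy)-2-hydroxyphenyl]ethan-1-one; 10 (E)-3-[3,4-bis(benzyloxy)phenyl]prop-2-en-1-yl methyl carbonate
Product: 11 1-[3,4-bis(benzyloxy)-2-{[(1S)-1-[3,4-bis(benzyloxy)phenyl]prop-2-en-1-yl]oxy}phenyl]ethan-1-one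
Conditions: 6, LiN(SiMe3)2 (1.0 equiv), THF, 0 °C; then 10, [Ir(cod)Cl]2 (2 mol%), (Sa,Sc,Sc)-O,O'-(1,1'-binaphthyl-2,2'-diyl) N,N-bis(1-phenylethyl)phosphoramidite (4 mol%, pre-activated with n-PrNH2), THF, rt
Reagents that add atoms: none
Why: Iridium-catalysed asymmetric allylic etherification (Hartwig type) lets the lithium phenoxide attack the aryl-substituted terminus of the iridium allyl, so that the branched ether forms and the chiral phosphoramidite sets C2 as (S).

Step 9
Reactants: 4 8-bromo-3,5,7,3',4'-penta-O-benzyl-(+)-catechin; 11 the (S)-aryl 1-arylallyl ether ketone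
Product: 15 1,1-diarylethene diene (ring A carrying the (S)-1-arylallyl ether at O1 and the C4 methylidene bound to C8 of penta-O-benzylcatechin), via aryllithium 12 (not isolated), via aryldichlorocerium 13 (not isolated), via tertiary carbinol 14 (not isolated)
Conditions: 4 (1.5 equiv), t-BuLi (3.1 equiv), THF, −78 °C; CeCl3 (anhydrous), −78 °C; 11, −78 → −20 °C; NH4Cl (aq); crude 14, PPTS (5 mol%), 4 Å MS, CH2Cl2, rt
Reagents that add atoms: none
Why: Bromine–lithium exchange, transmetallation to the weakly basic aryl-cerium and 1,2-addition to the methyl ketone (Imamoto organocerium addition, which suppresses enolisation) give a bis-aryl tertiary carbinol that loses water by an E1 path through the doubly aryl-stabilised cation under trace acid, with the C2 ether centre untouched.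

Step 10
Reactants: 15 1,1-diarylethene diene
Product: 16 (2S)-7,8-bis(benzyloxy)-2-[3,4-bis(benzyloxy)phenyl]-4-[(2R,3S)-3,5,7-tris(benzyloxy)-2-[3,4-bis(benzyloxy)phenyl]chroman-8-yl]-2H-chromene
Conditions: second-generation Hoveyda–Grubbs catalyst (10 mol%), 1,4-benzoquinone (20 mol%), CH2Cl2 (5 mM, degassed, argon sparge), 40 °C
Reagents that add atoms: none
Why: The ruthenium alkylidene loads on the monosubstituted C3 vinyl group, undergoes intramolecular [2+2] addition to the 1,1-diarylethene at C4 and cycloreverts, which expels ethylene and leaves the C3=C4 bond (Chauvin mechanism). The closest known reaction type is the ring-closing metathesis of 2-(1-arylvinyl)phenyl allyl ethers to 4-aryl-2H-chromenes. Ring C closes as a six-membered ring through a ruthenacyclobutane built on the two alkenes that ring A holds ortho to each other. No stereocentre is made and C2 is carried through unchanged; the new trisubstituted alkene is the handle from which C3 and C4 are set in step 11. The step needs ring closure to win over cross-metathesis and over migration of the allyl double bond, which the ortho tether, high dilution, the inertness of the 1,1-diarylethene towards homodimerisation and benzoquinone as a hydride scavenger should secure. The temperature is held at 40 °C so that the 2H-chromene does not lose its C2 configuration by electrocyclic ring opening.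

Step 11
Reactants: 16 the (2S)-4-aryl-2H-chromene
Product: 18 (2R,3S,4S)-7,8-bis(benzyloxy)-2-[3,4-bis(benzyloxy)phenyl]-4-[(2R,3S)-3,5,7-tris(benzyloxy)-2-[3,4-bis(benzyloxy)phenyl]chroman-8-yl]chroman-3-ol, via C3-alkylborane 17 (not isolated)
Conditions: BH3·THF (4 equiv), THF, 0 °C → rt; then NaOH (3 M), H2O2 (30%), 0 °C → rt
Reagents that add atoms: borane–tetrahydrofuran, B.C1CCOC1 (boron only in 17); hydrogen peroxide, OO (oxygen at C3 of 18)
Why: Hydroboration–oxidation adds boron to the less hindered C3 and hydrogen to the diaryl-substituted C4 in a syn fashion on the face anti to the C2 aryl group, and oxidation with retention then gives the 2,3-trans-3,4-trans array (C3 S, C4 S), as known for flav-3-enes going to 2,3-trans-flavan-3-ols.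

Step 12
Reactants: 18 the nona-O-benzyl dimer
Product: 19 (2R,3S,4S)-2-(3,4-dihydroxyphenyl)-4-[(2R,3S)-2-(3,4-dihydroxyphenyl)-3,5,7-trihydroxychroman-8-yl]chromane-3,7,8-triol (target)
Conditions: H2 (1 atm), Pd(OH)2/C, THF/MeOH/H2O, rt
Reagents that add atoms: none
Why: Hydrogenolysis of the nine benzyl ethers over Pd(OH)2/C under mild neutral conditions should leave the cyclic benzylic ethers O1–C2 and the C4–C8 bond intact, as is usual for benzylated proanthocyanidins.

**Compound list**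

1 | (+)-catechin, (2R,3S)-2-(3,4-dihydroxyphenyl)chromane-3,5,7-triol | Oc1cc(O)c2c(c1)O[C@H](c1ccc(O)c(O)c1)[C@@H](O)C2 | starting material
2 | 5,7,3',4'-tetra-O-benzyl-(+)-catechin | c1c(OCc5ccccc5)cc(OCc5ccccc5)c2c1O[C@H](c1ccc(OCc5ccccc5)c(OCc5ccccc5)c1)[C@@H](O)C2 | intermediate
3 | 8-bromo-5,7,3',4'-tetra-O-benzyl-(+)-catechin | Brc1c(OCc5ccccc5)cc(OCc5ccccc5)c2c1O[C@H](c1ccc(OCc5ccccc5)c(OCc5ccccc5)c1)[C@@H](O)C2 | intermediate
4 | 8-bromo-3,5,7,3',4'-penta-O-benzyl-(+)-catechin | Brc1c(OCc5ccccc5)cc(OCc5ccccc5)c2c1O[C@H](c1ccc(OCc5ccccc5)c(OCc5ccccc5)c1)[C@@H](OCc5ccccc5)C2 | intermediate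
5 | gallacetophenone, 1-(2,3,4-trihydroxyphenyl)ethan-1-one | CC(=O)c1ccc(O)c(O)c1O | starting material
6 | 1-[3,4-bis(benzyloxy)-2-hydroxyphenyl]ethan-1-one | CC(=O)c1ccc(OCc2ccccc2)c(OCc2ccccc2)c1O | intermediate
7 | 3,4-bis(benzyloxy)benzaldehyde | O=Cc1ccc(OCc2ccccc2)c(OCc2ccccc2)c1 | starting material
8 | ethyl (E)-3-[3,4-bis(benzyloxy)phenyl]prop-2-enoate | CCOC(=O)/C=C/c1ccc(OCc2ccccc2)c(OCc2ccccc2)c1 | intermediate
9 | (E)-3-[3,4-bis(benzyloxy)phenyl]prop-2-en-1-ol | OC/C=C/c1ccc(OCc2ccccc2)c(OCc2ccccc2)c1 | intermediate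
10 | (E)-3-[3,4-bis(benzyloxy)phenyl]prop-2-en-1-yl methyl carbonate | COC(=O)OC/C=C/c1ccc(OCc2ccccc2)c(OCc2ccccc2)c1 | intermediate
11 | 1-[3,4-bis(benzyloxy)-2-{[(1S)-1-[3,4-bis(benzyloxy)phenyl]prop-2-en-1-yl]oxy}phenyl]ethan-1-one | c5ccccc5COc1ccc([C@H](C=C)Oc3c(ccc(OCc5ccccc5)c3OCc5ccccc5)C(C)=O)cc1OCc5ccccc5 | intermediate
12 | 8-lithio-3,5,7,3',4'-penta-O-benzyl-(+)-catechin (not isolated) | [Li]c1c(OCc5ccccc5)cc(OCc5ccccc5)c2c1O[C@H](c1ccc(OCc5ccccc5)c(OCc5ccccc5)c1)[C@@H](OCc5ccccc5)C2 | intermediate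
13 | 8-(dichlorocerio)-3,5,7,3',4'-penta-O-benzyl-(+)-catechin (not isolated) | Cl[Ce](Cl)c1c(OCc5ccccc5)cc(OCc5ccccc5)c2c1O[C@H](c1ccc(OCc5ccccc5)c(OCc5ccccc5)c1)[C@@H](OCc5ccccc5)C2 | intermediate
14 | 1-[3,4-bis(benzyloxy)-2-{[(1S)-1-[3,4-bis(benzyloxy)phenyl]prop-2-en-1-yl]oxy}phenyl]-1-[(2R,3S)-3,5,7-tris(benzyloxy)-2-[3,4-bis(benzyloxy)phenyl]chroman-8-yl]ethan-1-ol, both epimers at the carbinol carbon (not isolated) | c5ccccc5COc1ccc([C@H](C=C)Oc3c(ccc(OCc5ccccc5)c3OCc5ccccc5)C(C)(O)c3c(OCc5ccccc5)cc(OCc5ccccc5)c4c3O[C@H](c3ccc(OCc5ccccc5)c(OCc5ccccc5)c3)[C@@H](OCc5ccccc5)C4)cc1OCc5ccccc5 | intermediate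
15 | (2R,3S)-3,5,7-tris(benzyloxy)-2-[3,4-bis(benzyloxy)phenyl]-8-{1-[3,4-bis(benzyloxy)-2-{[(1S)-1-[3,4-bis(benzyloxy)phenyl]prop-2-en-1-yl]oxy}phenyl]ethenyl}chromane | c5ccccc5COc1ccc([C@H](C=C)Oc3c(ccc(OCc5ccccc5)c3OCc5ccccc5)C(=C)c3c(OCc5ccccc5)cc(OCc5ccccc5)c4c3O[C@H](c3ccc(OCc5ccccc5)c(OCc5ccccc5)c3)[C@@H](OCc5ccccc5)C4)cc1OCc5ccccc5 | intermediate
16 | (2S)-7,8-bis(benzyloxy)-2-[3,4-bis(benzyloxy)phenyl]-4-[(2R,3S)-3,5,7-tris(benzyloxy)-2-[3,4-bis(benzyloxy)phenyl]chroman-8-yl]-2H-chromene | c5ccccc5COc1ccc([C@H]2Oc3c(ccc(OCc5ccccc5)c3OCc5ccccc5)C(c3c(OCc5ccccc5)cc(OCc5ccccc5)c4c3O[C@H](c3ccc(OCc5ccccc5)c(OCc5ccccc5)c3)[C@@H](OCc5ccccc5)C4)=C2)cc1OCc5ccccc5 | intermediate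
17 | C3-alkylborane from 16, with H at C4 and BH2 at C3 on the face anti to the C2 aryl group (not isolated) | c5ccccc5COc1ccc([C@H]2Oc3c(ccc(OCc5ccccc5)c3OCc5ccccc5)[C@@H](c3c(OCc5ccccc5)cc(OCc5ccccc5)c4c3O[C@H](c3ccc(OCc5ccccc5)c(OCc5ccccc5)c3)[C@@H](OCc5ccccc5)C4)[C@@H]2B)cc1OCc5ccccc5 | intermediate
18 | (2R,3S,4S)-7,8-bis(benzyloxy)-2-[3,4-bis(benzyloxy)phenyl]-4-[(2R,3S)-3,5,7-tris(benzyloxy)-2-[3,4-bis(benzyloxy)phenyl]chroman-8-yl]chroman-3-ol | c5ccccc5COc1ccc([C@H]2Oc3c(ccc(OCc5ccccc5)c3OCc5ccccc5)[C@@H](c3c(OCc5ccccc5)cc(OCc5ccccc5)c4c3O[C@H](c3ccc(OCc5ccccc5)c(OCc5ccccc5)c3)[C@@H](OCc5ccccc5)C4)[C@@H]2O)cc1OCc5ccccc5 | intermediate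
19 | (2R,3S,4S)-2-(3,4-dihydroxyphenyl)-4-[(2R,3S)-2-(3,4-dihydroxyphenyl)-3,5,7-trihydroxychroman-8-yl]chromane-3,7,8-triol | Oc1ccc([C@H]2Oc3c(ccc(O)c3O)[C@@H](c3c(O)cc(O)c4c3O[C@H](c3ccc(O)c(O)c3)[C@@H](O)C4)[C@@H]2O)cc1O | target

**Step count and risks**

Total step count: 12. Longest linear sequence: 8 steps (steps 5, 6, 7, 8, 9, 10, 11, 12, from aldehyde 7 to target 19).

Steps most likely to fail:

Step 10 (ring-closing metathesis). The ruthenium alkylidene formed at the vinyl group may fail to engage the 1,1-diarylethene, which is flanked by the 2,6-disubstituted ring D, so that intermolecular metathesis through the vinyl group or migration of the allyl double bond takes over. The fallback keeps the ring closure at C3–C4 but moves it to a stage where C4 carries a small silyloxy group instead of ring D. It sets out from ketone 11. TBSOTf and Et3N in CH2Cl2 give the silyl enol ether (S)-2-(tert-butyldimethylsilyloxy)vinyl diene F1. Second-generation Grubbs catalyst in CH2Cl2 at 40 °C closes ring C to the cyclic silyl enol ether (2S)-4-(tert-butyldimethylsilyloxy)-2H-chromene F2. Bu4NF buffered with AcOH in THF at 0 °C frees the (2S)-flavan-4-one F3. Aryldichlorocerium 13, made from bromide 4 as in step 9, adds to the ketone to give the 4-aryl-flavan-4-ol F4. Dehydration with PPTS as in step 9 returns to the route at chromene 16.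

Step 8 (iridium-catalysed etherification). The chelated, doubly ortho-substituted phenoxide may attack the iridium allyl too slowly, and the electron-rich branched ether may ionise again and leak to the linear cinnamyl ether with erosion of enantiopurity. The fallback sets out from aldehyde 7 and phenol 6 and uses a copper allenylidene instead of an iridium allyl. Ethynylmagnesium bromide in THF followed by Ac2O in the same flask gives the racemic propargylic acetate 1-[3,4-bis(benzyloxy)phenyl]prop-2-yn-1-yl acetate F5. Copper-catalysed enantioselective propargylic etherification of 6 ((CuOTf)2·C6H6, chiral pybox ligand, i-Pr2NEt, MeOH, −20 °C) gives the (S)-propargyl aryl ether F6. Semi-hydrogenation (H2, Pd/CaCO3 poisoned with Pb(OAc)2, quinoline, EtOAc) of the terminal alkyne returns to the route at ketone 11.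

Step 9 (aryl-cerium addition and dehydration). The hindered aryl-metal may deprotonate the methyl ketone instead of adding, or may not reach the carbonyl carbon between two ortho-substituted rings, so that protonation of the aryl-metal and recovery of the ketone take over. The fallback uses a non-enolisable aldehyde and brings the methyl group in last. It sets out from bromide 4, carbonate 10 and commercial 2,3,4-trihydroxybenzaldehyde (O=Cc1ccc(O)c(O)c1O). Dibenzylation as in step 4 gives 3,4-bis(benzyloxy)-2-hydroxybenzaldehyde F7. Etherification with 10 under the conditions of step 8 gives the (S)-allyl ether aldehyde F8. Aryllithium 12, from 4 and t-BuLi, adds at −78 °C to give the diarylmethanol F9. Dess–Martin periodinane in CH2Cl2 gives the diaryl ketone F10. MeMgBr in THF at 0 °C adds to this ketone and returns to the route at carbinol 14, which is dehydrated to 15 as in step 9.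

**Further compounds**

F1 | step 10 | 1-[3,4-bis(benzyloxy)-2-{[(1S)-1-[3,4-bis(benzyloxy)phenyl]prop-2-en-1-yl]oxy}phenyl]-1-(tert-butyldimethylsilyloxy)ethene | c5ccccc5COc1ccc([C@H](C=C)Oc3c(ccc(OCc5ccccc5)c3OCc5ccccc5)C(=C)O[Si](C)(C)C(C)(C)C)cc1OCc5ccccc5
F2 | step 10 | (2S)-7,8-bis(benzyloxy)-2-[3,4-bis(benzyloxy)phenyl]-4-(tert-butyldimethylsilyloxy)-2H-chromene | c5ccccc5COc1ccc([C@H]2Oc3c(ccc(OCc5ccccc5)c3OCc5ccccc5)C(O[Si](C)(C)C(C)(C)C)=C2)cc1OCc5ccccc5
F3 | step 10 | (2S)-7,8-bis(benzyloxy)-2-[3,4-bis(benzyloxy)phenyl]chroman-4-one | c5ccccc5COc1ccc([C@H]2Oc3c(ccc(OCc5ccccc5)c3OCc5ccccc5)C(=O)C2)cc1OCc5ccccc5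
F4 | step 10 | (2S)-7,8-bis(benzyloxy)-2-[3,4-bis(benzyloxy)phenyl]-4-[(2R,3S)-3,5,7-tris(benzyloxy)-2-[3,4-bis(benzyloxy)phenyl]chroman-8-yl]chroman-4-ol, both epimers at C4 | c5ccccc5COc1ccc([C@H]2Oc3c(ccc(OCc5ccccc5)c3OCc5ccccc5)C(O)(c3c(OCc5ccccc5)cc(OCc5ccccc5)c4c3O[C@H](c3ccc(OCc5ccccc5)c(OCc5ccccc5)c3)[C@@H](OCc5ccccc5)C4)C2)cc1OCc5ccccc5
F5 | step 8 | 1-[3,4-bis(benzyloxy)phenyl]prop-2-yn-1-yl acetate, racemic | CC(=O)OC(C#C)c1ccc(OCc2ccccc2)c(OCc2ccccc2)c1
F6 | step 8 | 1-[3,4-bis(benzyloxy)-2-{[(1S)-1-[3,4-bis(benzyloxy)phenyl]prop-2-yn-1-yl]oxy}phenyl]ethan-1-one | c5ccccc5COc1ccc([C@H](C#C)Oc3c(ccc(OCc5ccccc5)c3OCc5ccccc5)C(C)=O)cc1OCc5ccccc5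
F7 | step 9 | 3,4-bis(benzyloxy)-2-hydroxybenzaldehyde | O=Cc1ccc(OCc2ccccc2)c(OCc2ccccc2)c1O
F8 | step 9 | 3,4-bis(benzyloxy)-2-{[(1S)-1-[3,4-bis(benzyloxy)phenyl]prop-2-en-1-yl]oxy}benzaldehyde | c5ccccc5COc1ccc([C@H](C=C)Oc3c(ccc(OCc5ccccc5)c3OCc5ccccc5)C=O)cc1OCc5ccccc5
F9 | step 9 | [3,4-bis(benzyloxy)-2-{[(1S)-1-[3,4-bis(benzyloxy)phenyl]prop-2-en-1-yl]oxy}phenyl][(2R,3S)-3,5,7-tris(benzyloxy)-2-[3,4-bis(benzyloxy)phenyl]chroman-8-yl]methanol, both epimers at the carbinol carbon | c5ccccc5COc1ccc([C@H](C=C)Oc3c(ccc(OCc5ccccc5)c3OCc5ccccc5)C(O)c3c(OCc5ccccc5)cc(OCc5ccccc5)c4c3O[C@H](c3ccc(OCc5ccccc5)c(OCc5ccccc5)c3)[C@@H](OCc5ccccc5)C4)cc1OCc5ccccc5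
F10 | step 9 | [3,4-bis(benzyloxy)-2-{[(1S)-1-[3,4-bis(benzyloxy)phenyl]prop-2-en-1-yl]oxy}phenyl][(2R,3S)-3,5,7-tris(benzyloxy)-2-[3,4-bis(benzyloxy)phenyl]chroman-8-yl]methanone | c5ccccc5COc1ccc([C@H](C=C)Oc3c(ccc(OCc5ccccc5)c3OCc5ccccc5)C(=O)c3c(OCc5ccccc5)cc(OCc5ccccc5)c4c3O[C@H](c3ccc(OCc5ccccc5)c(OCc5ccccc5)c3)[C@@H](OCc5ccccc5)C4)cc1OCc5ccccc5
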